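Labdane numbering is used throughout. Ring B is cut at C5–C10 and C7–C8, which leaves a chain in which O-2 and C-19 of ring A are tied as a γ-lactone. In one flask, hydrogen-atom transfer to the C10=C20 alkene gives the tertiary C-10 radical, which closes ring A by 6-exo Giese addition to the C5=C6–C7 enal; the C-7 aldehyde then condenses with the unmasked C8–C17 aldehyde to close ring B. The step exploits the syn-axial O-2/C-19/C-20 triad of ring A: the lactone bridge steers C-20 beneath it. The C-17 enal later gives the exocyclic methylene. (R)-Limonene supplies C-1, C-8 to C-13, C-16, C-17 and C-20.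

Key step: step 10

Assumption: the (R)-configured phosphoric acid of step 2 is taken to direct allyl transfer to the Re face of an aliphatic aldehyde, as it does for benzaldehyde; if the sense is opposite, the (S)-acid is used.

Step 1
Reactants: 1 (R)-(+)-limonene
Product: 3 allylboronate 4,4,5,5-tetramethyl-2-{2-[(1R)-4-methylcyclohex-3-en-1-yl]prop-2-en-1-yl}-1,3,2-dioxaborolane, via allyllithium 2 (not isolated)
Conditions: n-BuLi, TMEDA, hexane, 25 °C; then i-PrOBpin, THF, −78 → 25 °C
Reagents that add atoms: 2-isopropoxy-4,4,5,5-tetramethyl-1,3,2-dioxaborolane, CC(C)OB1OC(C)(C)C(C)(C)O1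
Why: Allylic lithiation of limonene by TMEDA-activated n-BuLi should occur at the isopropenyl methyl group to give a symmetrical 2-substituted allyllithium, which is trapped by the borate (borylation) without touching the ring stereocentre that becomes C-9.

Step 2
Reactants: 3 allylboronate; 4 methyl 4-oxobutanoate
Product: 6 (5S)-5-{2-[(1R)-4-methylcyclohex-3-en-1-yl]prop-2-en-1-yl}oxolan-2-one, via hydroxy ester 5 (not isolated)
Conditions: (R)-3,3′-bis(2,4,6-triisopropylphenyl)-1,1′-binaphthyl-2,2′-diyl hydrogen phosphate (5 mol %), PhMe, −30 °C; aqueous work-up; then TsOH (cat.), CH2Cl2, 25 °C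
Reagents that add atoms: none
Why: Chiral phosphoric acid-catalysed allylboration through a closed chair transition state should deliver the allyl group to the Re face of the aldehyde, so the catalyst sets C-2, and the γ-hydroxy ester lactonises under acid; the minor C-2 epimer is a diastereomer and can be removed.

Step 3
Reactants: 6 lactone
Product: 7 (5S)-5-{2-[(1R)-4-methylcyclohex-3-en-1-yl]prop-2-en-1-yl}-2-oxooxolane-3-carbaldehyde (C-3 epimers, mainly the hydroxymethylene tautomer)
Conditions: NaH, HCO2Et, EtOH (cat.), Et2O, 0 → 25 °C; HCl work-up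
Reagents that add atoms: ethyl formate, CCOC=O
Why: Crossed Claisen condensation (α-formylation) at the only acidic position, C-4, is driven by formation of the stabilised hydroxymethylene enolate and introduces C-5.

Step 4
Reactants: 7 formyl lactone
Product: 8 (3R,5R)-3-methyl-5-{2-[(1R)-4-methylcyclohex-3-en-1-yl]prop-2-en-1-yl}-2-oxooxolane-3-carbaldehyde (formyl cis to the 5-substituent)
Conditions: K2CO3, MeI, acetone, 25 °C
Reagents that add atoms: iodomethane, CI
Why: C-Alkylation of the β-dicarbonyl enolate with the soft electrophile should take place anti to the C-2 substituent of the butyrolactone (1,3-induction), which sets the quaternary C-4 with C-5 cis to C-1.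

Step 5
Reactants: 8 methylated formyl lactone
Product: 9 (3R,5R)-3-methyl-5-{2-[(1R)-4-methylcyclohex-3-en-1-yl]prop-2-en-1-yl}-3-[(1E)-3-oxoprop-1-en-1-yl]oxolan-2-one
Conditions: Ph3P=CHCHO, PhMe, 90 °C
Reagents that add atoms: (triphenylphosphoranylidene)acetaldehyde, O=CC=P(c1ccccc1)(c1ccccc1)c1ccccc1
Why: Wittig olefination with the stabilised formyl ylide should give the E-enal (C-6, C-7), because the non-enolisable aldehyde 8 is activated by the lactone carbonyl and the conjugated product is less electrophilic.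

Step 6
Reactants: 9 enal lactone
Product: 11 (3R,5R)-3-methyl-5-[(3R)-2-methylidene-6-oxo-3-(2-oxoethyl)heptyl]-3-[(1E)-3-oxoprop-1-en-1-yl]oxolan-2-one, via epoxide 10 (not isolated)
Conditions: m-CPBA (1.0 equiv), NaHCO3, CH2Cl2, 0 °C; then H5IO6, THF/H2O, 0 → 25 °C
Reagents that add atoms: m-chloroperoxybenzoic acid, OOC(=O)c1cccc(Cl)c1; water, O
Why: Prilezhaev epoxidation should be fastest at the trisubstituted ring alkene (the C10=C20 alkene and the enal are far less nucleophilic), and periodic acid cleaves the epoxide through the diol (glycol cleavage) to the C-13 ketone and the C-17 aldehyde.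

Step 7
Reactants: 11 keto dialdehyde
Product: 12 (3R,5R)-5-[(3R)-3-(2,2-dimethoxyethyl)-2-methylidene-6-oxoheptyl]-3-[(1E)-3,3-dimethoxyprop-1-en-1-yl]-3-methyloxolan-2-one
Conditions: HC(OMe)3, CeCl3·7H2O (cat.), MeOH, 25 °C
Reagents that add atoms: trimethyl orthoformate, COC(OC)OC
Why: Lanthanide-catalysed acetalisation is selective for aldehydes over ketones, so both aldehydes are masked and the C-13 ketone stays free.

Step 8
Reactants: 12 bis-acetal ketone
Product: 13 ethyl (2E,6R)-6-(2,2-dimethoxyethyl)-8-{(2R,4R)-4-[(1E)-3,3-dimethoxyprop-1-en-1-yl]-4-methyl-5-oxooxolan-2-yl}-3-methyl-7-methylideneoct-2-enoate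
Conditions: (i-PrO)2P(O)CH2CO2Et, NaH, THF, 0 → 50 °C
Reagents that add atoms: ethyl 2-(diisopropoxyphosphoryl)acetate, CCOC(=O)CP(=O)(OC(C)C)OC(C)C
Why: Horner–Wadsworth–Emmons olefination of the methyl ketone adds C-14 and C-15, the bulky phosphonate should favour the E-enoate, and the acetals and the non-enolisable lactone are stable to the base.

Step 9
Reactants: 13 enoate bis-acetal
Product: 14 ethyl (2E,6R)-6-(2,2-dimethoxyethyl)-3-methyl-7-methylidene-8-{(2R,4R)-4-methyl-5-oxo-4-[(1E)-3-oxoprop-1-en-1-yl]oxolan-2-yl}oct-2-enoate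
Conditions: oxalic acid (cat.), wet SiO2, CH2Cl2, 0 °C
Reagents that add atoms: water, O
Why: Acid-catalysed acetal hydrolysis should be much faster for the allylic acetal, which ionises to a conjugated oxocarbenium ion, so the enal is released while the C-17 acetal is kept.

Step 10
Reactants: 14 enal acetal
Product: 17 ethyl (13E)-17-oxolabda-7,13-dien-19,2-olid-15-oate, via ring-A aldehyde 15 (not isolated), via dialdehyde 16 (not isolated)
Conditions: Fe(acac)3 (30 mol %), PhSiH3, EtOH, 60 °C; then H2O, CF3CO2H, dibenzylammonium trifluoroacetate, THF, 50 °C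
Reagents that add atoms: water, O
Why: An iron hydride formed from Fe(acac)3 and PhSiH3 transfers a hydrogen atom to C-20 of the 1,1-disubstituted alkene, and the tertiary C-10 radical adds to C-5 of the enal in a 6-exo-trig Giese cyclisation that closes ring A, the α-formyl radical being reduced and protonated to aldehyde 15 while the masked C-17 acetal leaves the transient enolate nothing to attack. Aqueous acid then frees the C-17 aldehyde (16), and the secondary ammonium salt forms the less hindered enamine at C-8, which adds to the C-7 aldehyde (6-exo-trig aldol) and dehydrates to the cyclohexene carbaldehyde, closing ring B. The closest known reaction types are the metal hydride-initiated reductive radical conjugate addition of alkenes to enals and the amine salt-mediated aldol condensation of dialdehydes. C-10 is controlled by the lactone bridge, which forces O-2 and C-19 axial so that the smaller methyl group C-20 takes the position under the bridge and C-9 the equatorial one, and C-5 is controlled by the chair transition state with the enal equatorial, which puts H-5 anti to C-20 and gives the trans-decalin on ring B closure. The step needs 6-exo attack on the enal instead of 5-exo attack on the side-chain enoate, secured by the more electrophilic β-monosubstituted enal on the cis-lactone tether, and enolisation towards C-8 instead of C-6, secured by C-6 lying next to C-5 between two quaternary carbons.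

Step 11
Reactants: 17 enal
Product: 18 C-17 tosylhydrazone of 17
Conditions: TsNHNH2, EtOH, 25 °C
Reagents that add atoms: p-toluenesulfonyl hydrazide, Cc1ccc(cc1)S(=O)(=O)NN
Why: Hydrazone formation at the only aldehyde or ketone carbonyl of 17 should be clean and leaves the lactone and the enoate untouched.

Step 12
Reactants: 18 tosylhydrazone
Product: 20 ethyl (13E)-labda-8(17),13-dien-19,2-olid-15-oate, via tosylhydrazine 19 (not isolated)
Conditions: catecholborane, CHCl3, 0 °C; then NaOAc·3H2O, 60 °C
Reagents that add atoms: none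
Why: Reduction of the α,β-unsaturated tosylhydrazone followed by sulfinate loss gives an allylic diazene whose retro-ene loss of N2 delivers hydrogen to C-7 and moves the double bond to C8=C17 (reductive 1,3-transposition), so the exocyclic methylene forms without a new stereocentre.

Step 13
Reactants: 20 lactone ester
Product: 21 target, (13E)-2-hydroxylabda-8(17),13-diene-15,19-dioic acid in the enantiomeric series shown by its SMILES
Conditions: LiOH, THF/MeOH/H2O, 50 °C; then 1 M HCl to pH 4, 0 °C
Reagents that add atoms: lithium hydroxide, [Li+].[OH-]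
Why: Saponification should open the strained bridged lactone to the C-2 alcohol and C-19 carboxylate and hydrolyse the ethyl ester, with cold mild acidification to avoid relactonisation and no stereocentre affected.

Compound list
1 | (R)-(+)-limonene, (4R)-1-methyl-4-(prop-1-en-2-yl)cyclohex-1-ene | C=C(C)[C@@H]1CCC(C)=CC1 | starting material
2 | {2-[(1R)-4-methylcyclohex-3-en-1-yl]prop-2-en-1-yl}lithium | [Li]CC(=C)[C@@H]1CCC(C)=CC1 | intermediate
3 | 4,4,5,5-tetramethyl-2-{2-[(1R)-4-methylcyclohex-3-en-1-yl]prop-2-en-1-yl}-1,3,2-dioxaborolane | CC1(C)OB(CC(=C)[C@@H]2CCC(C)=CC2)OC1(C)C | intermediate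
4 | methyl 4-oxobutanoate | COC(=O)CCC=O | starting material
5 | methyl (4S)-4-hydroxy-6-[(1R)-4-methylcyclohex-3-en-1-yl]hept-6-enoate | COC(=O)CC[C@H](O)CC(=C)[C@@H]1CCC(C)=CC1 | intermediate
6 | (5S)-5-{2-[(1R)-4-methylcyclohex-3-en-1-yl]prop-2-en-1-yl}oxolan-2-one | O=C1O[C@H](CC(=C)[C@@H]2CCC(C)=CC2)CC1 | intermediate
7 | (5S)-5-{2-[(1R)-4-methylcyclohex-3-en-1-yl]prop-2-en-1-yl}-2-oxooxolane-3-carbaldehyde (C-3 epimers, hydroxymethylene tautomer) | O=CC1C[C@@H](CC(=C)[C@@H]2CCC(C)=CC2)OC1=O | intermediate
8 | (3R,5R)-3-methyl-5-{2-[(1R)-4-methylcyclohex-3-en-1-yl]prop-2-en-1-yl}-2-oxooxolane-3-carbaldehyde | O=C1O[C@H](CC(=C)[C@@H]2CCC(C)=CC2)C[C@]1(C)C=O | intermediate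
9 | (3R,5R)-3-methyl-5-{2-[(1R)-4-methylcyclohex-3-en-1-yl]prop-2-en-1-yl}-3-[(1E)-3-oxoprop-1-en-1-yl]oxolan-2-one | O=C1O[C@H](CC(=C)[C@@H]2CCC(C)=CC2)C[C@]1(C)/C=C/C=O | intermediate
10 | epoxide of the cyclohexene double bond of 9 (both epoxide diastereomers) | O=C1O[C@H](CC(=C)[C@@H]2CCC3(C)OC3C2)C[C@]1(C)/C=C/C=O | intermediate
11 | (3R,5R)-3-methyl-5-[(3R)-2-methylidene-6-oxo-3-(2-oxoethyl)heptyl]-3-[(1E)-3-oxoprop-1-en-1-yl]oxolan-2-one | O=C1O[C@H](CC(=C)[C@@H](CC=O)CCC(C)=O)C[C@]1(C)/C=C/C=O | intermediate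
12 | (3R,5R)-5-[(3R)-3-(2,2-dimethoxyethyl)-2-methylidene-6-oxoheptyl]-3-[(1E)-3,3-dimethoxyprop-1-en-1-yl]-3-methyloxolan-2-one | O=C1O[C@H](CC(=C)[C@@H](CC(OC)OC)CCC(C)=O)C[C@]1(C)/C=C/C(OC)OC | intermediate
13 | ethyl (2E,6R)-6-(2,2-dimethoxyethyl)-8-{(2R,4R)-4-[(1E)-3,3-dimethoxyprop-1-en-1-yl]-4-methyl-5-oxooxolan-2-yl}-3-methyl-7-methylideneoct-2-enoate | O=C1O[C@H](CC(=C)[C@@H](CC(OC)OC)CC/C(C)=C/C(=O)OCC)C[C@]1(C)/C=C/C(OC)OC | intermediate
14 | ethyl (2E,6R)-6-(2,2-dimethoxyethyl)-3-methyl-7-methylidene-8-{(2R,4R)-4-methyl-5-oxo-4-[(1E)-3-oxoprop-1-en-1-yl]oxolan-2-yl}oct-2-enoate | O=C1O[C@H](CC(=C)[C@@H](CC(OC)OC)CC/C(C)=C/C(=O)OCC)C[C@]1(C)/C=C/C=O | intermediate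
15 | ethyl (13E)-17,17-dimethoxy-7-oxo-7,8-secolabd-13-en-19,2-olid-15-oate (O-2, C-19 and C-20 on one face of ring A, H-5 on the other; C-2, C-4, C-5, C-9, C-10 as in 21) | O=CC[C@H]1[C@@](C)(C[C@@H]2C[C@@]1(C)C(=O)O2)[C@@H](CC(OC)OC)CC/C(C)=C/C(=O)OCC | intermediate
16 | ethyl (13E)-7,17-dioxo-7,8-secolabd-13-en-19,2-olid-15-oate (configuration as in 15) | O=CC[C@H]1[C@@](C)(C[C@@H]2C[C@@]1(C)C(=O)O2)[C@@H](CC=O)CC/C(C)=C/C(=O)OCC | intermediate
17 | ethyl (13E)-17-oxolabda-7,13-dien-19,2-olid-15-oate (trans-decalin, configuration as in 21) | O=CC1=CC[C@H]2[C@@](C)(C[C@@H]3C[C@@]2(C)C(=O)O3)[C@@H]1CC/C(C)=C/C(=O)OCC | intermediate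
18 | C-17 tosylhydrazone of 17 | Cc1ccc(cc1)S(=O)(=O)NN=CC1=CC[C@H]2[C@@](C)(C[C@@H]3C[C@@]2(C)C(=O)O3)[C@@H]1CC/C(C)=C/C(=O)OCC | intermediate
19 | allylic N′-alkyl tosylhydrazine from 18 (C-17 is CH2–NH–NH–Ts; held in the flask as its catecholboryl derivative) | Cc1ccc(cc1)S(=O)(=O)NNCC1=CC[C@H]2[C@@](C)(C[C@@H]3C[C@@]2(C)C(=O)O3)[C@@H]1CC/C(C)=C/C(=O)OCC | intermediate
20 | ethyl (13E)-labda-8(17),13-dien-19,2-olid-15-oate (configuration as in 21) | C=C1CC[C@H]2[C@@](C)(C[C@@H]3C[C@@]2(C)C(=O)O3)[C@@H]1CC/C(C)=C/C(=O)OCC | intermediate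
21 | (13E)-2-hydroxylabda-8(17),13-diene-15,19-dioic acid, enantiomer as drawn (2-OH, C-19 and C-20 syn-axial, H-5 anti to C-20, C-11 equatorial) | C=C1CC[C@H]2[C@@](C)(C[C@@H](O)C[C@@]2(C)C(=O)O)[C@@H]1CC/C(C)=C/C(=O)O | target

Total step count: 13. Longest linear sequence: 13 steps, from 1 to 21 (4 enters in step 2).

Steps most likely to fail

Step 10. The tertiary C-10 radical may be quenched by a second hydrogen-atom transfer before the hindered 6-exo closure onto C-5, which would simply hydrogenate the C10=C20 alkene; to a lesser extent the condensation may enolise towards C-6. The fallback sets out from 14 and comes back at 15. Markovnikov hydration of the C10=C20 alkene (Co(acac)2, PhSiH3, O2, Mukaiyama hydration) would give the tertiary alcohol F1. Acylation with methyl chlorooxoacetate (Et3N, DMAP) would give the methyl oxalate F2, and half-saponification with CsOH the caesium oxalate F3. Visible-light photoredox decarboxylation (Ir[dF(CF3)ppy]2(dtbbpy)PF6, blue light, DME/DMF/H2O) then generates the same C-10 radical with no metal hydride or silane in the flask, so the slow cyclisation is not outrun by reduction. This gives 15, which is unmasked and condensed to 17 as a separate operation under the second-stage conditions of step 10.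

Step 4. The methylation may show poor facial selectivity, O-methylation of the hydroxymethylene enolate, or loss of the formyl group by retro-Claisen cleavage. The fallback sets out from 6 and comes back at 9. Palladium-catalysed α-alkenylation of the lithium enolate of 6 (LiHMDS, Pd2(dba)3, P(t-Bu)3, (E)-1-bromo-3,3-dimethoxyprop-1-ene) would attach the C5–C7 arm directly as the α-alkenyl lactone F4, which has no enolisable oxygen. Deprotonation to the extended enolate and C-methylation (LiHMDS, MeI), again anti to the C-2 substituent, would give the quaternary acetal F5. Mild hydrolysis (PPTS, wet acetone) would give 9.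

Step 9. Both acetals may be lost instead of only the allylic one. The fallback sets out from 13 and comes back at 14. Complete hydrolysis (aqueous CF3CO2H, THF) would give the dialdehyde F6. Kinetic re-acetalisation (HC(OMe)3, CeCl3·7H2O, MeOH, 0 °C, stopped early) would then mask only the saturated C-17 aldehyde, because the conjugated aldehyde reacts much more slowly.

Further compounds
F1 | step 10 | tertiary C-10 alcohol from hydration of 14 (both C-10 epimers) | O=C1O[C@H](CC(C)(O)[C@@H](CC(OC)OC)CC/C(C)=C/C(=O)OCC)C[C@]1(C)/C=C/C=O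
F2 | step 10 | methyl oxalate of F1 | O=C1O[C@H](CC(C)(OC(=O)C(=O)OC)[C@@H](CC(OC)OC)CC/C(C)=C/C(=O)OCC)C[C@]1(C)/C=C/C=O
F3 | step 10 | caesium oxalate of F1 | O=C1O[C@H](CC(C)(OC(=O)C(=O)[O-])[C@@H](CC(OC)OC)CC/C(C)=C/C(=O)OCC)C[C@]1(C)/C=C/C=O.[Cs+]
F4 | step 4 | (5S)-3-[(1E)-3,3-dimethoxyprop-1-en-1-yl]-5-{2-[(1R)-4-methylcyclohex-3-en-1-yl]prop-2-en-1-yl}oxolan-2-one (C-3 epimers) | COC(OC)/C=C/C1C[C@@H](CC(=C)[C@@H]2CCC(C)=CC2)OC1=O
F5 | step 4 | (3R,5R)-3-[(1E)-3,3-dimethoxyprop-1-en-1-yl]-3-methyl-5-{2-[(1R)-4-methylcyclohex-3-en-1-yl]prop-2-en-1-yl}oxolan-2-one | O=C1O[C@H](CC(=C)[C@@H]2CCC(C)=CC2)C[C@]1(C)/C=C/C(OC)OC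
F6 | step 9 | ethyl (2E,6R)-3-methyl-7-methylidene-8-{(2R,4R)-4-methyl-5-oxo-4-[(1E)-3-oxoprop-1-en-1-yl]oxolan-2-yl}-6-(2-oxoethyl)oct-2-enoate | O=C1O[C@H](CC(=C)[C@@H](CC=O)CC/C(C)=C/C(=O)OCC)C[C@]1(C)/C=C/C=O
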